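**Retrosynthetic overview**

- Numbering follows phthalide: C1 lactone C=O, O2, C3, C3a, C4–C7, C7a, and C8 as the first side-chain carbon; primes mark the propellane half. The cyclobutane C6–C7–C3a'–C7a' is the seam between two C12 butylidene-dihydrophthalide halves. Cutting C6–C7a' and C7–C3a' gives a cyclohexadiene lactone (C6=C7) and a tetrasubstituted enone-type lactone (C3a'=C7a').
- Enabling feature: quaternary C7a' carries the lactone carbonyl C1' and sits next to C7' of the C6'=C7' alkene. With C7' written as a ketone, C7a' is the central carbon of a 1,3-dicarbonyl. That gives a two-point handle for a chiral Lewis acid, an electrophilic radical terminus in the triplet, and a regiospecific precursor of C6'=C7' (only C6' can enolise).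
- Masks: the unprimed butylidene is parked as a methyl pseudo-ester, which raises the diene triplet and removes a rotor and a competing alkene. C8' carries SiMe3, which caps C8' and holds the 3'E geometry. Both masks leave together as MeOSiMe3 in the last step.
- Ring order: both carbocycles come from one Dieckmann product and one common enol triflate. Lactone B follows by anti iodocyclisation and lactone A by Ag-catalysed 5-exo-dig closure. The cyclobutane is closed last, by a catalytic enantioselective crossed [2+2] that forms both quaternary carbons and all four stereocentres.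

Key step: step 11

Remark 1: the target SMILES is read as 3Z in the unprimed half and 3'E in the primed half (propyl trans to O2', cis to C3a').
Remark 2: the sense of induction of the Sc–pybox complex on chelate 8 is not known. The ligand enantiomer is chosen, from the result of the first run, to deliver 17.

**Step 1**
Reactants: 1 diethyl 3-oxoheptanedioate
Product: 2 ethyl 2-hydroxy-6-oxocyclohex-1-ene-1-carboxylate (enol of the 2,6-dione)
Conditions: NaOEt (1.1 equiv), EtOH, reflux; then 1 M HCl
Reagents that add atoms: none
Why: Dieckmann condensation, in which the doubly activated C2 carbanion attacks the remote ester to close the six-membered ring and the acidic tricarbonyl enolate is the thermodynamic sink.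

**Step 2**
Reactants: 2 ethyl 2-hydroxy-6-oxocyclohex-1-ene-1-carboxylate
Product: 3 ethyl 6-oxo-2-{[(trifluoromethyl)sulfonyl]oxy}cyclohex-1-ene-1-carboxylate
Conditions: Tf2O, i-Pr2NEt, CH2Cl2, −78 °C
Reagents that add atoms: triflic anhydride, O=S(=O)(OS(=O)(=O)C(F)(F)F)C(F)(F)F
Why: O-sulfonylation of an enolised symmetrical 1,3-dione, whose two ring carbonyls are equivalent, so a single vinylogous acyl triflate can form.

**Step 3**
Reactants: 3 enol triflate; 4 ethynyltrimethylsilane
Product: 5 ethyl 6-oxo-2-[(trimethylsilyl)ethynyl]cyclohex-1-ene-1-carboxylate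
Conditions: PdCl2(PPh3)2 (2 mol %), CuI (4 mol %), i-Pr2NEt, THF, rt
Reagents that add atoms: ethynyltrimethylsilane (4), C#C[Si](C)(C)C
Why: Sonogashira coupling of an electron-poor β-triflyloxy enone, with a hindered amine to avoid addition–elimination at the β-carbon.

**Step 4**
Reactants: 5 silyl enynone ester
Product: 6 (3E)-3-[iodo(trimethylsilyl)methylidene]-5,6-dihydro-2-benzofuran-1,7(3H,4H)-dione (I trans to O2, SiMe3 cis to O2)
Conditions: ICl (1.2 equiv), CH2Cl2, −78 → 0 °C
Reagents that add atoms: iodine monochloride, ClI
Why: Electrophilic iodocyclisation of an alkynyl ester, in which charge builds up β to silicon on the ring-bound alkyne carbon, so the ester oxygen closes 5-exo anti to iodine and chloride removes the ethyl group.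

**Step 5**
Reactants: 6 vinyl iodide; 7 n-propylzinc bromide
Product: 8 (3Z)-3-[1-(trimethylsilyl)butylidene]-5,6-dihydro-2-benzofuran-1,7(3H,4H)-dione (propyl cis to C3a, SiMe3 cis to O2)
Conditions: Pd(dppf)Cl2 (5 mol %), THF, rt
Reagents that add atoms: n-propylzinc bromide (7), CCC[Zn]Br
Why: Negishi coupling of a 1-iodo-1-silylalkene proceeds with retention, so propyl takes the place of iodine, and the ketone and lactone tolerate the organozinc reagent.

**Step 6**
Reactants: 3 enol triflate; 9 pent-1-yne
Product: 10 ethyl 6-oxo-2-(pent-1-yn-1-yl)cyclohex-1-ene-1-carboxylate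
Conditions: PdCl2(PPh3)2 (2 mol %), CuI (4 mol %), i-Pr2NEt, THF, rt
Reagents that add atoms: pent-1-yne (9), C#CCCC
Why: The same Sonogashira coupling as in step 3, carried out on the common triflate.

**Step 7**
Reactants: 10 enynone ester
Product: 11 ethyl 6-hydroxy-2-(pent-1-yn-1-yl)cyclohex-1-ene-1-carboxylate (racemic)
Conditions: NaBH4, CeCl3·7H2O, MeOH, −78 °C
Reagents that add atoms: none
Why: Luche reduction gives clean 1,2-reduction of the enone, and the new stereocentre is erased in step 8.

**Step 8**
Reactants: 11 allylic alcohol
Product: 13 ethyl 2-(pent-1-yn-1-yl)cyclohexa-1,5-diene-1-carboxylate, via allylic mesylate 12 (not isolated)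
Conditions: MsCl, Et3N, CH2Cl2, 0 °C; then DBU, rt
Reagents that add atoms: methanesulfonyl chloride, CS(=O)(=O)Cl (its atoms stay only in 12)
Why: Mesylation followed by E2 elimination, which is regiospecific because only the CH2 next to the carbinol carries β-hydrogens, and which gives the conjugated diene.

**Step 9**
Reactants: 13 dienyne ester
Product: 14 2-(pent-1-yn-1-yl)cyclohexa-1,5-diene-1-carboxylic acid
Conditions: LiOH, THF/H2O, 0 °C → rt, under Ar; then 1 M HCl
Reagents that add atoms: lithium hydroxide, [Li+].[OH-]
Why: Ester saponification, with air excluded to prevent aromatisation of the dihydrobenzoate.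

**Step 10**
Reactants: 14 dienyne acid
Product: 16 3-butyl-3-methoxy-4,5-dihydro-2-benzofuran-1(3H)-one (racemic methyl pseudo-ester), via (Z)-ligustilide 15 (not isolated)
Conditions: AgNO3 (10 mol %), MeOH, rt, dark; then CSA (5 mol %), 0 °C, short contact
Reagents that add atoms: methanol, CO
Why: Ag(I)-catalysed anti 5-exo-dig lactonisation of a (Z)-2-en-4-ynoic acid closes lactone A, and kinetic acid-catalysed Markovnikov addition of MeOH to the enol ester then gives the cyclic pseudo-ester.

**Step 11**
Reactants: 8 silyl dienone lactone; 16 pseudo-ester diene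
Product: 17 crossed [2+2] adduct (6S,7R,3a'S,7a'R; both carbocycles on one face of the cyclobutane, lactone B on the face of H6/H7; C3 epimers)
Conditions: 8 (1 equiv), 16 (5 equiv), Ru(bpy)3(PF6)2 (2.5 mol %), Sc(OTf)3 (10 mol %), t-Bu-pybox (15 mol %, whichever enantiomer gives 17), i-PrOAc/MeCN 3:1, degassed, blue LED, 0 °C
Reagents that add atoms: none
Why: Proposed new method: Sc(III)–pybox should bind 8 through the C7'=O/C1'=O pair and lower the triplet of the bound dienone below that of excited Ru(bpy)3(2+), so that only the chiral chelate is sensitised while free 8 and diene 16 lie too high; the closest known reaction type is the Lewis acid/Ru dual-catalytic enantioselective [2+2] of chelating enones with 1,3-dienes, which has not been shown for a tetrasubstituted 2-acyl enone lactone. The triplet should react stepwise: its electrophilic, malonyl-type terminus C7a' bonds to the unhindered diene terminus C6 (tertiary 1,3-dicarbonyl radicals add to alkenes in this sense, and the known diene cases join the enone α-carbon to the diene terminus), which gives an allyl/allyl 1,4-biradical (C7–C7a–C3a and C3a'–C3'–C8'). After intersystem crossing the only ring formed is the cyclobutane, closed by C7–C3a' radical recombination of the 1,4-biradical, because bonding at C8' would put a trans C3a'=C3' bond into a six-membered ring (the dienone is held s-trans by the lactone) and bonding at C3a would join two fully substituted carbons. C7a' and C3a' are controlled by the ligand, whose tert-butyl group covers one face of the flat chelate; C6 and C7 follow from suprafacial addition to the cis ring alkene (cis 6–4 fusion) and from the fold that lays ring A over the flat C7'=O/C4'H2 side of 8 rather than over the C3' side that carries propyl and SiMe3. The step needs crossed rather than homo addition (secured by selective excitation of bound 8 and by excess 16), one reacting alkene per partner (C6'=C7' is stored as the ketone, C8' is capped by SiMe3, the butylidene of 16 is stored as the pseudo-ester, C3a=C7a is internal and tetrasubstituted) and head-to-head regiochemistry (secured by the two allyl radicals). If the exocyclic C3'=C8' bond twists in the triplet it should relax to the same isomer, since the other one presses SiMe3 against C4'H2.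

**Step 12**
Reactants: 17 keto adduct
Product: 18 C7' enol triflate (C6'=C7'–OTf)
Conditions: N-(5-chloro-2-pyridyl)triflimide (1.3 equiv) premixed with 17, then KHMDS (1.1 equiv) added slowly, THF, −78 °C
Reagents that add atoms: N-(5-chloro-2-pyridyl)bis(trifluoromethanesulfonimide), O=S(=O)(N(c1ccc(Cl)cn1)S(=O)(=O)C(F)(F)F)C(F)(F)F
Why: Kinetic enolate O-triflation with internal quench, in which the ketone can enolise only toward C6' because C7a' is quaternary, and no stereocentre is touched.

**Step 13**
Reactants: 18 enol triflate
Product: 19 C6'=C7' alkene (pseudo-ester and SiMe3 still in place)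
Conditions: Pd(OAc)2 (5 mol %), PPh3 (10 mol %), HCO2H, n-Bu3N, DMF, 60 °C
Reagents that add atoms: none
Why: Pd-catalysed formate reduction of an enol triflate (formate-to-hydride transfer with loss of CO2), which leaves the vinylsilane, the pseudo-ester and the lactones untouched.

**Step 14**
Reactants: 19 doubly masked dimer
Product: 21 target (3Z,3'E,6S,7R,3a'S,7a'R), via C8'-silyl dimer 20 (not isolated)
Conditions: CSA (20 mol %), toluene, 0 → 40 °C, stopped at full conversion of 20
Reagents that add atoms: none
Why: Acid-catalysed E1 loss of MeOH from the pseudo-ester through an allyl-stabilised acyloxocarbenium ion gives the more stable 3Z alkene, and the released MeOH feeds the ipso-protodesilylation of the vinylsilane (β-silyl cation, retention), so H replaces Si cis to O2' and the 3'E alkene results.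

**Compound list**

| No. | Name | SMILES | Role |
|---|---|---|---|
| 1 | diethyl 3-oxoheptanedioate | CCOC(=O)CC(=O)CCCC(=O)OCC | starting material |
| 2 | ethyl 2-hydroxy-6-oxocyclohex-1-ene-1-carboxylate | CCOC(=O)C1=C(O)CCCC1=O | intermediate |
| 3 | ethyl 6-oxo-2-(triflyloxy)cyclohex-1-ene-1-carboxylate | CCOC(=O)C1=C(OS(=O)(=O)C(F)(F)F)CCCC1=O | intermediate |
| 4 | ethynyltrimethylsilane | C#C[Si](C)(C)C | starting material |
| 5 | ethyl 6-oxo-2-[(trimethylsilyl)ethynyl]cyclohex-1-ene-1-carboxylate | CCOC(=O)C1=C(C#C[Si](C)(C)C)CCCC1=O | intermediate |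
| 6 | (3E)-3-[iodo(trimethylsilyl)methylidene]-5,6-dihydro-2-benzofuran-1,7(3H,4H)-dione | O=C1CCCC2=C1C(=O)O/C2=C(/I)[Si](C)(C)C | intermediate |
| 7 | n-propylzinc bromide | CCC[Zn]Br | starting material |
| 8 | (3Z)-3-[1-(trimethylsilyl)butylidene]-5,6-dihydro-2-benzofuran-1,7(3H,4H)-dione | O=C1CCCC2=C1C(=O)O/C2=C(/CCC)[Si](C)(C)C | intermediate |
| 9 | pent-1-yne | C#CCCC | starting material |
| 10 | ethyl 6-oxo-2-(pent-1-yn-1-yl)cyclohex-1-ene-1-carboxylate | CCOC(=O)C1=C(C#CCCC)CCCC1=O | intermediate |
| 11 | ethyl 6-hydroxy-2-(pent-1-yn-1-yl)cyclohex-1-ene-1-carboxylate (racemic) | CCOC(=O)C1=C(C#CCCC)CCCC1O | intermediate |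
| 12 | allylic mesylate of 11 | CCOC(=O)C1=C(C#CCCC)CCCC1OS(C)(=O)=O | intermediate |
| 13 | ethyl 2-(pent-1-yn-1-yl)cyclohexa-1,5-diene-1-carboxylate | CCOC(=O)C1=C(C#CCCC)CCC=C1 | intermediate |
| 14 | 2-(pent-1-yn-1-yl)cyclohexa-1,5-diene-1-carboxylic acid | OC(=O)C1=C(C#CCCC)CCC=C1 | intermediate |
| 15 | (Z)-ligustilide | CCC/C=C1\OC(=O)C2=C1CCC=C2 | intermediate |
| 16 | 3-butyl-3-methoxy-4,5-dihydro-2-benzofuran-1(3H)-one (racemic) | CCCCC1(OC)OC(=O)C2=C1CCC=C2 | intermediate |
| 17 | keto [2+2] adduct (C3 epimers) | CCCCC1(OC)OC(=O)C2=C1CC[C@H]1[C@@H]2[C@@]23CCCC(=O)[C@@]12C(=O)O/C3=C(/CCC)[Si](C)(C)C | intermediate |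
| 18 | C7' enol triflate | CCCCC1(OC)OC(=O)C2=C1CC[C@H]1[C@@H]2[C@@]23CCC=C(OS(=O)(=O)C(F)(F)F)[C@@]12C(=O)O/C3=C(/CCC)[Si](C)(C)C | intermediate |
| 19 | doubly masked dimer | CCCCC1(OC)OC(=O)C2=C1CC[C@H]1[C@@H]2[C@@]23CCC=C[C@@]12C(=O)O/C3=C(/CCC)[Si](C)(C)C | intermediate |
| 20 | C8'-silyl dimer | CCC/C=C1\OC(=O)C2=C1CC[C@H]1[C@@H]2[C@@]23CCC=C[C@@]12C(=O)O/C3=C(/CCC)[Si](C)(C)C | intermediate |
| 21 | target | CCC/C=C1\OC(=O)C2=C1CC[C@H]1[C@@H]2[C@@]23CCC=C[C@@]12C(=O)O/C3=C/CCC | target |

Total step count: 14.
Longest linear sequence: 11 (steps 1, 2, 6–14).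

**Steps most likely to fail**

1. **Step 11.**
   - Energy transfer may not discriminate between bound 8, free 8 and 16.
   - The triplet may decay by twisting about C3'=C8' faster than it bonds.
   - The biradical may revert to the partners.
   - Facial shielding of the chelate may be poor.
   - Fallback (known chemistry): starting from 8 and 16, the classical enone–olefin [2+2] photocycloaddition is run without Lewis acid or sensitiser (366 nm, Pyrex, large excess of 16). This gives 17 together with its mirror-image series, ent-adduct F1. The two are separated by preparative HPLC on a chiral stationary phase, and the route is rejoined at 17.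

2. **Step 14.**
   - The oxocarbenium ion may live long enough for rotation, so that retention is lost.
   - The freed 3'E enol ester may be re-protonated and drift to 3'Z.
   - The cation next to the cyclobutane may rearrange.
   - Fallback: starting from 19, non-protic elimination (TMSOTf, Et3N, CH2Cl2, −78 → 0 °C) gives isolated 20. Iododesilylation with retention (NIS, MeCN) then gives the (3'Z)-1-iodobutylidene dimer F2. Pd-catalysed hydrodeiodination with retention (Pd(PPh3)4, HCO2H, n-Bu3N) rejoins the route at 21.

3. **Step 4.**
   - 6-endo closure to the pyranone or ipso-iododesilylation may compete on this electron-poor alkyne.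
   - Fallback: starting from 5, neutral ester cleavage (Me3SnOH, 1,2-dichloroethane, 70 °C) gives 6-oxo-2-[(trimethylsilyl)ethynyl]cyclohex-1-ene-1-carboxylic acid F3. Iodolactonisation of its carboxylate (NIS, NaHCO3, MeCN; 5-exo, anti) rejoins the route at 6.

**Further compounds**
F1 | step 11 | ent-adduct (mirror-image series of 17, C3 epimers) | CCCCC1(OC)OC(=O)C2=C1CC[C@@H]1[C@H]2[C@]23CCCC(=O)[C@]12C(=O)O/C3=C(/CCC)[Si](C)(C)C
F2 | step 14 | (3'Z)-1-iodobutylidene dimer | CCC/C=C1\OC(=O)C2=C1CC[C@H]1[C@@H]2[C@@]23CCC=C[C@@]12C(=O)O/C3=C(/CCC)I
F3 | step 4 | 6-oxo-2-[(trimethylsilyl)ethynyl]cyclohex-1-ene-1-carboxylic acid | OC(=O)C1=C(C#C[Si](C)(C)C)CCCC1=O
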